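## Retrosynthetic overview

- Both heterocycles are closed last, in one flask: the dehydrohydantoin from an oxalimidate and an N-methylcarbamoyl donor, the 2-aminoimidazole by guanylation and cyclocondensation of a β-hydroxy-α-amino ketone (bonds N3–C2 and N1–C5).
- The amino ketone comes from a trans-5-aryl-2-oxazolin-4-yl benzyl ketone (a masked threo amino alcohol) by hydrolysis.
- That ketone comes from the oxazoline-4-carboxamide and a 4-silyloxybenzyl Grignard reagent.
- The oxazoline comes from anisaldehyde and an isocyanoacetamide by catalytic asymmetric isocyanide aldol reaction, which sets the (R)-carbinol centre.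
- Ring order: oxazoline (temporary, first step), then dehydrohydantoin and imidazole together in the last step; both benzene rings are bought.

Assumption: the SMILES is read as the (R)-carbinol, and the isocyanoacetyl morpholine and the silyl-protected 4-hydroxybenzyl chloride are taken as catalogue building blocks.

## Route

Step 1
Reactants: 1 4-methoxybenzaldehyde; 2 2-isocyano-1-(morpholin-4-yl)ethan-1-one
Product: 3 [(4S,5R)-5-(4-methoxyphenyl)-4,5-dihydro-1,3-oxazol-4-yl](morpholin-4-yl)methanone
Conditions: [Au(c-C6H11NC)2]BF4 (1 mol %), (R)-N-methyl-N-[2-(piperidin-1-yl)ethyl]-1-[(S)-1′,2-bis(diphenylphosphino)ferrocenyl]ethylamine (1.1 mol %), CH2Cl2, 25 °C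
Reagents that add atoms: none
Why: Hayashi–Ito asymmetric isocyanide aldol reaction: the ligand's terminal amine deprotonates the isocyanoacetamide coordinated to the cationic metal centre of [Au(c-C6H11NC)2]BF4, the ion pair adds to one face of the aldehyde and the alkoxide closes onto the isocyanide carbon, giving the trans-oxazoline whose C5 (R) becomes the carbinol centre of the target, while C4 is only a placeholder.

Step 2
Reactants: 3 [(4S,5R)-5-(4-methoxyphenyl)-4,5-dihydro-1,3-oxazol-4-yl](morpholin-4-yl)methanone; 4 tert-butyl[4-(chloromethyl)phenoxy]dimethylsilane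
Product: 6 1-[(4S,5R)-5-(4-methoxyphenyl)-4,5-dihydro-1,3-oxazol-4-yl]-2-{4-[(tert-butyldimethylsilyl)oxy]phenyl}ethan-1-one, via benzylmagnesium chloride 5 (not isolated)
Conditions: 4, Mg, Et2O, 0 °C; then 3, THF, −78 → −20 °C; aq NH4Cl
Reagents that add atoms: none
Why: Acylation of a Grignard reagent by a morpholine amide (Weinreb-type ketone synthesis): the chelated tetrahedral adduct survives until the quench, so only one benzyl group is delivered; no stereocentre is formed, C5 is untouched, and any epimerisation at C4 is without consequence.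

Step 3
Reactants: 6 1-[(4S,5R)-5-(4-methoxyphenyl)-4,5-dihydro-1,3-oxazol-4-yl]-2-{4-[(tert-butyldimethylsilyl)oxy]phenyl}ethan-1-one
Product: 7 (3S,4R)-3-amino-1-{4-[(tert-butyldimethylsilyl)oxy]phenyl}-4-hydroxy-4-(4-methoxyphenyl)butan-2-one hydrochloride
Conditions: HCl (1.25 M in MeOH, 3 equiv), H2O (3 equiv), THF, 0 °C → rt; evaporate, triturate with Et2O
Reagents that add atoms: hydrogen chloride, SMILES Cl
Why: Acid hydrolysis of a 2-unsubstituted 2-oxazoline (water adds to the protonated C2, methanolysis removes the formyl group) frees the threo amino alcohol without breaking the C–O bond at the carbinol carbon, so (R) is retained, and the hydrochloride resists self-condensation and retro-aldol cleavage; no new stereocentre.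

Step 4
Reactants: 7 (3S,4R)-3-amino-1-{4-[(tert-butyldimethylsilyl)oxy]phenyl}-4-hydroxy-4-(4-methoxyphenyl)butan-2-one hydrochloride; 8 ethyl 2-ethoxy-2-iminoacetate; 9 2,5-dioxopyrrolidin-1-yl N-methylcarbamate; 10 methyl N-methylcarbamimidothioate hydroiodide
Product: 15 4-({4-[(R)-hydroxy(4-methoxyphenyl)methyl]-5-[(4-hydroxyphenyl)methyl]-1-methyl-1H-imidazol-2-yl}amino)-1-methyl-1H-imidazole-2,5-dione, via lactim ether 11 (not isolated), via isothiourea 12 (not isolated), via acylguanidine 13 (not isolated), via silyl ether 14 (not isolated)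
Conditions: 8, 9, Et3N, MeCN, 0 °C → rt; then 10, Et3N, rt; then 7, Et3N, 0 → 40 °C; then Bu4NF, AcOH, THF, 0 °C
Reagents that add atoms: none
Why: Proposed new method: the imidate nitrogen of 8 takes the N-methylcarbamoyl group from active carbamate 9 and the new urea NH closes onto the neighbouring ester (5-exo-trig imide formation) to give lactim ether 11, the first ring; the unsubstituted nitrogen of 10 displaces ethoxide from 11 to give isothiourea 12, whose carbon is activated by the vinylogous diacyl substituent, so the primary amine of 7 displaces methanethiol and forms acylguanidine 13 in which NHMe is the only nucleophilic nitrogen left; NHMe adds to the ketone and water is lost to give the aromatic imidazole, the second ring, with N-methyl next to the benzyl-bearing carbon (Marckwald-type closure), the C3 centre vanishing and the carbinol carbon, never involved in a bond change, keeping (R); fluoride then cleaves the aryl silyl ether; the closest known chemistry is aminolysis of lactim ethers and of N-acyl-S-methylisothioureas and the cyclocondensation of α-amino ketones with cyanamide or acylguanidines to 2-aminoimidazoles.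

## Compound list

1 | 4-methoxybenzaldehyde | COc1ccc(C=O)cc1 | starting material
2 | 2-isocyano-1-(morpholin-4-yl)ethan-1-one | [C-]#[N+]CC(=O)N1CCOCC1 | starting material
3 | [(4S,5R)-5-(4-methoxyphenyl)-4,5-dihydro-1,3-oxazol-4-yl](morpholin-4-yl)methanone | O=C([C@H]1N=CO[C@@H]1c1ccc(OC)cc1)N1CCOCC1 | intermediate
4 | tert-butyl[4-(chloromethyl)phenoxy]dimethylsilane | CC(C)(C)[Si](C)(C)Oc1ccc(CCl)cc1 | starting material
5 | {4-[(tert-butyldimethylsilyl)oxy]benzyl}magnesium chloride | CC(C)(C)[Si](C)(C)Oc1ccc(C[Mg]Cl)cc1 | intermediate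
6 | 1-[(4S,5R)-5-(4-methoxyphenyl)-4,5-dihydro-1,3-oxazol-4-yl]-2-{4-[(tert-butyldimethylsilyl)oxy]phenyl}ethan-1-one | O=C(Cc1ccc(O[Si](C)(C)C(C)(C)C)cc1)[C@H]1N=CO[C@@H]1c1ccc(OC)cc1 | intermediate
7 | (3S,4R)-3-amino-1-{4-[(tert-butyldimethylsilyl)oxy]phenyl}-4-hydroxy-4-(4-methoxyphenyl)butan-2-one hydrochloride | COc1ccc([C@@H](O)[C@H]([NH3+])C(=O)Cc2ccc(O[Si](C)(C)C(C)(C)C)cc2)cc1.[Cl-] | intermediate
8 | ethyl 2-ethoxy-2-iminoacetate | CCOC(=N)C(=O)OCC | starting material
9 | 2,5-dioxopyrrolidin-1-yl N-methylcarbamate | CNC(=O)ON1C(=O)CCC1=O | starting material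
10 | methyl N-methylcarbamimidothioate hydroiodide | CNC(=N)SC.I | starting material
11 | 4-ethoxy-1-methyl-1H-imidazole-2,5-dione | CCOC1=NC(=O)N(C)C1=O | intermediate
12 | methyl N-methyl-N′-(1-methyl-2,5-dioxo-2,5-dihydro-1H-imidazol-4-yl)carbamimidothioate | CNC(SC)=NC1=NC(=O)N(C)C1=O | intermediate
13 | 1-[(3S,4R)-1-{4-[(tert-butyldimethylsilyl)oxy]phenyl}-4-hydroxy-4-(4-methoxyphenyl)-2-oxobutan-3-yl]-3-methyl-2-(1-methyl-2,5-dioxo-2,5-dihydro-1H-imidazol-4-yl)guanidine | COc1ccc([C@@H](O)[C@H](NC(NC)=NC2=NC(=O)N(C)C2=O)C(=O)Cc2ccc(O[Si](C)(C)C(C)(C)C)cc2)cc1 | intermediate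
14 | 4-({5-({4-[(tert-butyldimethylsilyl)oxy]phenyl}methyl)-4-[(R)-hydroxy(4-methoxyphenyl)methyl]-1-methyl-1H-imidazol-2-yl}amino)-1-methyl-1H-imidazole-2,5-dione | COc1ccc([C@@H](O)c2nc(NC3=NC(=O)N(C)C3=O)n(C)c2Cc2ccc(O[Si](C)(C)C(C)(C)C)cc2)cc1 | intermediate
15 | 4-({4-[(R)-hydroxy(4-methoxyphenyl)methyl]-5-[(4-hydroxyphenyl)methyl]-1-methyl-1H-imidazol-2-yl}amino)-1-methyl-1H-imidazole-2,5-dione | COc1ccc([C@@H](O)c2nc(NC3=NC(=O)N(C)C3=O)n(C)c2Cc2ccc(O)cc2)cc1 | target

## Step count, risks and fallbacks

Total step count: 4. Longest linear sequence: 4 steps (1 and 2 → 3 → 6 → 7 → 15); building blocks 4, 8, 9 and 10 enter directly.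

**Most likely to fail, first: step 4.** The free base of 7 can undergo retro-aldol cleavage or dimerise before it is guanylated, and the amine may attack C4 of the dehydrohydantoin in 12 instead of the isothiourea carbon. The fallback sets out from 7 and comes back at 15; it builds the imidazole on a simple acyl-activated guanidine and forms the dehydrohydantoin attachment last. Compound 7 with ethoxycarbonyl isothiocyanate (Et3N, CH2Cl2, 0 °C) gives the N-ethoxycarbonyl thiourea F1. MeNH2 and EDC·HCl convert F1 into the acylguanidine, which closes at once through its NHMe nitrogen to the ethyl imidazol-2-ylcarbamate F2. KOH in aqueous EtOH at 60 °C removes the carbamate and the aryl silyl ether to give the 2-amino-1-methylimidazole phenol F3. F3 then displaces ethoxide from lactim ether 11, made beforehand from 8 and 9, in MeCN to give 15.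

**Second: step 3.** Acid may ionise the 4-methoxybenzylic C–O bond of the protonated oxazoline, which would erode the carbinol configuration, and the salt 7 may be hard to handle. The fallback sets out from 6 and comes back at 15; it opens the oxazoline without acid. 2-(Trimethylsilyl)ethyl chloroformate with NaHCO3 in THF–H2O at 0 °C acylates the ring nitrogen, and water opens the oxazolinium ion to the N-protected O-formyl amino ketone F4. KHCO3 in MeOH at 0 °C removes the formate to give the carbamate-protected amino alcohol F5. Bu4NF in THF then removes the silylethyl carbamate and the aryl silyl ether in the presence of isothiourea 12 (made beforehand from 8, 9 and 10). The free amino ketone phenol F6 is guanylated as it forms and closes to 15.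

**Third: step 2.** Reagent 5 may deprotonate C4 of 3 (ring opening, retro-aldol, loss of enantiomeric purity), and its preparation suffers from Wurtz coupling. The fallback sets out from 3 and comes back at 6; it goes through the aldehyde oxidation level. Cp2Zr(H)Cl in THF reduces the morpholine amide of 3 to the oxazoline-4-carbaldehyde F7. Reagent 5 adds to F7 at −78 °C to give the secondary alcohol F8 as an epimer mixture. Dess–Martin periodinane oxidises F8 to 6.

## Further compounds

F1 | step 4 | ethyl N-{[(3S,4R)-1-{4-[(tert-butyldimethylsilyl)oxy]phenyl}-4-hydroxy-4-(4-methoxyphenyl)-2-oxobutan-3-yl]carbamothioyl}carbamate | COc1ccc([C@@H](O)[C@H](NC(=S)NC(=O)OCC)C(=O)Cc2ccc(O[Si](C)(C)C(C)(C)C)cc2)cc1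
F2 | step 4 | ethyl N-{5-({4-[(tert-butyldimethylsilyl)oxy]phenyl}methyl)-4-[(R)-hydroxy(4-methoxyphenyl)methyl]-1-methyl-1H-imidazol-2-yl}carbamate | COc1ccc([C@@H](O)c2nc(NC(=O)OCC)n(C)c2Cc2ccc(O[Si](C)(C)C(C)(C)C)cc2)cc1
F3 | step 4 | 4-({2-amino-4-[(R)-hydroxy(4-methoxyphenyl)methyl]-1-methyl-1H-imidazol-5-yl}methyl)phenol | COc1ccc([C@@H](O)c2nc(N)n(C)c2Cc2ccc(O)cc2)cc1
F4 | step 3 | (1R,2S)-4-{4-[(tert-butyldimethylsilyl)oxy]phenyl}-1-(4-methoxyphenyl)-3-oxo-2-({[2-(trimethylsilyl)ethoxy]carbonyl}amino)butyl formate | COc1ccc([C@@H](OC=O)[C@H](NC(=O)OCC[Si](C)(C)C)C(=O)Cc2ccc(O[Si](C)(C)C(C)(C)C)cc2)cc1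
F5 | step 3 | 2-(trimethylsilyl)ethyl N-[(3S,4R)-1-{4-[(tert-butyldimethylsilyl)oxy]phenyl}-4-hydroxy-4-(4-methoxyphenyl)-2-oxobutan-3-yl]carbamate | COc1ccc([C@@H](O)[C@H](NC(=O)OCC[Si](C)(C)C)C(=O)Cc2ccc(O[Si](C)(C)C(C)(C)C)cc2)cc1
F6 | step 3 | (3S,4R)-3-amino-4-hydroxy-1-(4-hydroxyphenyl)-4-(4-methoxyphenyl)butan-2-one | COc1ccc([C@@H](O)[C@H](N)C(=O)Cc2ccc(O)cc2)cc1
F7 | step 2 | (4S,5R)-5-(4-methoxyphenyl)-4,5-dihydro-1,3-oxazole-4-carbaldehyde | O=C[C@H]1N=CO[C@@H]1c1ccc(OC)cc1
F8 | step 2 | 2-{4-[(tert-butyldimethylsilyl)oxy]phenyl}-1-[(4R,5R)-5-(4-methoxyphenyl)-4,5-dihydro-1,3-oxazol-4-yl]ethan-1-ol (ring geometry as in 6, carbinol epimers) | OC(Cc1ccc(O[Si](C)(C)C(C)(C)C)cc1)[C@H]1N=CO[C@@H]1c1ccc(OC)cc1
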